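The oxolane (O1, C2–C5; C6 is the carbinol carbon on C2) is traced back to a cyclobutanone in which C2 and C5 are bonded directly; peracid later inserts O1 into this sacrificial bond. The key step, a dichloroketene [2+2] cycloaddition to a Z-configured 1,3-diarylallyl silyl ether, forms C3–C4 and C2–C5 together, closes the four-membered ring and sets C2 and C3. It exploits two features: the cis arrangement of the C2 side chain and the C3 anisyl group, which is a Z alkene in latent form, and the O1 bridge between C2 and C5. The precursor is the (S,Z)-triisopropylsilyl ether already carrying C6, which steers the ketene to one alkene face.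

Key step: step 4

Remark on labels: the target labels O1, C2, C3, C4, C5 and C6 are used for the same atoms in every intermediate.
Remark on C6: the alkynylation must give the (R)-propargylic alcohol; the descriptor becomes (S) on semihydrogenation and (R) again after ring expansion through priority changes alone, with no change in space.
Remark on C4: any kinetic delivery to C4 (proton, hydrogen atom or electrophile) arrives anti to the anisyl group, so a single chlorine kept at C4 would sit cis to the aryl group and be the wrong epimer for an invertive displacement. Both chlorines are therefore removed, and the C4 oxygen is brought in trans by enolate hydroxylation and then inverted.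
Assumption: the (S)-BINOL/titanium alkynylation is taken to add the alkynyl group to the Si face of the aldehyde (giving the R alcohol); this is to be confirmed by MTPA ester analysis on the first batch, and (R)-BINOL is used instead if the sense is opposite.

Step 1
Reactants: 1 4-ethynylanisole; 2 3,4-dimethoxybenzaldehyde
Product: 4 (R)-1-(3,4-dimethoxyphenyl)-3-(4-methoxyphenyl)prop-2-yn-1-ol, via ethyl[(4-methoxyphenyl)ethynyl]zinc 3 (not isolated)
Conditions: 1, Et2Zn, toluene, reflux; then (S)-BINOL (20 mol %), Ti(OiPr)4 (50 mol %), 2, CH2Cl2, rt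
Reagents that add atoms: none
Why: Titanium–BINOLate-catalysed addition of a preformed alkynylzinc to an aryl aldehyde (asymmetric alkynylation) is established for arylacetylene/aryl aldehyde pairs, and the ligand is expected to direct the alkynyl group to the Si face, setting C6 in the spatial arrangement required in the target.

Step 2
Reactants: 4 (R)-1-(3,4-dimethoxyphenyl)-3-(4-methoxyphenyl)prop-2-yn-1-ol
Product: 5 (R)-{[1-(3,4-dimethoxyphenyl)-3-(4-methoxyphenyl)prop-2-yn-1-yl]oxy}tri(propan-2-yl)silane
Conditions: TIPSCl, imidazole, DMAP (cat.), DMF, rt → 40 °C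
Reagents that add atoms: triisopropylsilyl chloride, CC(C)[Si](Cl)(C(C)C)C(C)C
Why: Imidazole-mediated silylation of a secondary propargylic alcohol is routine and acid-free, so the ionisable benzylic C6–O bond is not put at risk and C6 is untouched.

Step 3
Reactants: 5 (R)-{[1-(3,4-dimethoxyphenyl)-3-(4-methoxyphenyl)prop-2-yn-1-yl]oxy}tri(propan-2-yl)silane
Product: 6 (S,Z)-{[1-(3,4-dimethoxyphenyl)-3-(4-methoxyphenyl)prop-2-en-1-yl]oxy}tri(propan-2-yl)silane
Conditions: H2 (1 atm), Pd/CaCO3 poisoned with Pb(OAc)2, quinoline, EtOAc, rt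
Reagents that add atoms: none
Why: Syn delivery of hydrogen on the poisoned palladium surface (alkyne semihydrogenation) should give the Z alkene, with quinoline and the bulky propargylic silyl ether restraining over-reduction and C6 playing no part.

Step 4
Reactants: 6 (S,Z)-{[1-(3,4-dimethoxyphenyl)-3-(4-methoxyphenyl)prop-2-en-1-yl]oxy}tri(propan-2-yl)silane; 7 trichloroacetyl chloride
Product: 9 (3R,4S)-2,2-dichloro-4-[(S)-(3,4-dimethoxyphenyl){[tri(propan-2-yl)silyl]oxy}methyl]-3-(4-methoxyphenyl)cyclobutan-1-one, via dichloroketene 8 (not isolated)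
Conditions: 7 (slow addition), Zn–Cu couple, Et2O/DME, rt
Reagents that add atoms: none
Why: Zinc strips two chlorines from 7 to give dichloroketene 8, which adds to the alkene in a concerted but asynchronous [2+2] cycloaddition: the electrophilic carbonyl carbon C5 bonds to C2 while positive charge builds at the anisyl-stabilised C3, which closes onto the CCl2 carbon C4. The closest known reaction type is the dichloroketene cycloaddition to styrenes and cis-1,2-disubstituted alkenes that gives 2,2-dichloro-3-arylcyclobutanones. The cyclobutanone ring (C2, C3, C4, C5) is closed by intermolecular cycloaddition, both ring bonds being made in the one step with the alkene reacting suprafacially. C2 and C3 should come out cis because the Z geometry is retained; their absolute sense is set by C6, whose hydrogen eclipses the alkene to avoid A(1,3) strain with the anisyl group, so that the triisopropylsilyloxy group screens one face and the ketene enters on the other. The step needs regio-, facial and chemoselectivity: the first is secured by the anisyl group, the second by the bulky silyl ether, and the third by the hindered, weakly basic ether oxygen, which resists acylation (the entry to a ketene-Claisen rearrangement), and by DME, which binds ZnCl2 before it can ionise the benzylic, allylic C6–O bond.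

Step 5
Reactants: 9 (3R,4S)-2,2-dichloro-4-[(S)-(3,4-dimethoxyphenyl){[tri(propan-2-yl)silyl]oxy}methyl]-3-(4-methoxyphenyl)cyclobutan-1-one
Product: 10 (2S,3R)-2-[(S)-(3,4-dimethoxyphenyl){[tri(propan-2-yl)silyl]oxy}methyl]-3-(4-methoxyphenyl)cyclobutan-1-one
Conditions: Zn–Cu couple, NH4Cl, MeOH, rt
Reagents that add atoms: none
Why: Reductive dechlorination of an α,α-dichlorocyclobutanone by zinc through its zinc enolate is standard, the near-neutral methanolic medium spares the silyl ether and does not enolise toward C2, and no stereocentre is touched.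

Step 6
Reactants: 10 (2S,3R)-2-[(S)-(3,4-dimethoxyphenyl){[tri(propan-2-yl)silyl]oxy}methyl]-3-(4-methoxyphenyl)cyclobutan-1-one
Product: 11 (4S,5S)-5-[(R)-(3,4-dimethoxyphenyl){[tri(propan-2-yl)silyl]oxy}methyl]-4-(4-methoxyphenyl)oxolan-2-one
Conditions: mCPBA, NaHCO3, CH2Cl2, 0 °C → rt
Reagents that add atoms: 3-chloroperoxybenzoic acid, OOC(=O)c1cccc(Cl)c1
Why: In this Baeyer–Villiger oxidation of a strained ketone the more substituted C2 should migrate in preference to the C4 methylene, with retention of configuration, so O1 enters the C2–C5 bond and the cis C2/C3 relationship is carried into the γ-lactone, while the aryl ethers and the silyl ether are inert to buffered peracid.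

Step 7
Reactants: 11 (4S,5S)-5-[(R)-(3,4-dimethoxyphenyl){[tri(propan-2-yl)silyl]oxy}methyl]-4-(4-methoxyphenyl)oxolan-2-one
Product: 13 (3R,4R,5S)-5-[(R)-(3,4-dimethoxyphenyl){[tri(propan-2-yl)silyl]oxy}methyl]-3-hydroxy-4-(4-methoxyphenyl)oxolan-2-one, via sodium lactone enolate 12 (not isolated)
Conditions: NaN(SiMe3)2, THF, −78 °C; then 2-(benzenesulfonyl)-3-phenyloxaziridine, −78 °C; AcOH quench
Reagents that add atoms: 2-(benzenesulfonyl)-3-phenyloxaziridine, O=S(=O)(N1OC1c1ccccc1)c1ccccc1
Why: Electrophilic hydroxylation of a lactone enolate by an N-sulfonyloxaziridine is reliable, the reagent should reach C4 on the face opposite the C3 anisyl group and the cis C2 side chain to give the 3,4-trans alcohol, and the enolate has no β-leaving group, so C2 and C3 are safe.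

Step 8
Reactants: 13 (3R,4R,5S)-5-[(R)-(3,4-dimethoxyphenyl){[tri(propan-2-yl)silyl]oxy}methyl]-3-hydroxy-4-(4-methoxyphenyl)oxolan-2-one
Product: 14 (3S,4S,5S)-5-[(R)-(3,4-dimethoxyphenyl){[tri(propan-2-yl)silyl]oxy}methyl]-4-(4-methoxyphenyl)-2-oxooxolan-3-yl benzoate
Conditions: PhCO2H, PPh3, DIAD, THF, 0 °C → rt
Reagents that add atoms: benzoic acid, OC(=O)c1ccccc1
Why: In this Mitsunobu esterification benzoate displaces the α-carbonyl oxyphosphonium ion by SN2, inverting C4 so that its oxygen becomes cis to the anisyl group (all-cis ring); the departing phosphine oxide is not nucleophilic, so no epimerisation by exchange can follow, and the C3 hydrogen is syn to the leaving group, which disfavours elimination.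

Step 9
Reactants: 14 (3S,4S,5S)-5-[(R)-(3,4-dimethoxyphenyl){[tri(propan-2-yl)silyl]oxy}methyl]-4-(4-methoxyphenyl)-2-oxooxolan-3-yl benzoate
Product: 15 (2S,3R,4S,5R)-5-(3,4-dimethoxyphenyl)-3-(4-methoxyphenyl)-5-{[tri(propan-2-yl)silyl]oxy}pentane-1,2,4-triol
Conditions: LiAlH4, THF, 0 °C
Reagents that add atoms: none
Why: Hydride reduction opens the lactone to the 1,4-diol and cleaves the benzoate in the same operation without touching any stereocentre, the triisopropylsilyl ether or the aryl methyl ethers.

Step 10
Reactants: 15 (2S,3R,4S,5R)-5-(3,4-dimethoxyphenyl)-3-(4-methoxyphenyl)-5-{[tri(propan-2-yl)silyl]oxy}pentane-1,2,4-triol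
Product: 17 (3S,4R,5S)-5-[(R)-(3,4-dimethoxyphenyl){[tri(propan-2-yl)silyl]oxy}methyl]-4-(4-methoxyphenyl)oxolan-3-ol, via primary 4-methylbenzenesulfonate 16 (not isolated)
Conditions: TsCl (1.1 equiv), pyridine, 0 °C → rt; then 50 °C
Reagents that add atoms: none
Why: Sulfonylation should select the only primary hydroxyl (C5), after which the neutral C2 hydroxyl displaces the sulfonate in a 5-exo-tet Williamson closure that leaves C2 unchanged, whereas epoxide formation from the C4 hydroxyl requires an alkoxide and should not compete in pyridine.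

Step 11
Reactants: 17 (3S,4R,5S)-5-[(R)-(3,4-dimethoxyphenyl){[tri(propan-2-yl)silyl]oxy}methyl]-4-(4-methoxyphenyl)oxolan-3-ol
Product: 18 (3S,4R,5S)-5-[(R)-(3,4-dimethoxyphenyl)(hydroxy)methyl]-4-(4-methoxyphenyl)oxolan-3-ol
Conditions: Bu4NF, THF, rt
Reagents that add atoms: none
Why: Fluoride cleaves the Si–O bond at silicon (silyl ether deprotection), so the C6 configuration is retained and the diol product is stable to the mildly basic medium.

Compound list
1 | 4-ethynylanisole (1-ethynyl-4-methoxybenzene) | COc1ccc(C#C)cc1 | starting material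
2 | 3,4-dimethoxybenzaldehyde | COc1ccc(C=O)cc1OC | starting material
3 | ethyl[(4-methoxyphenyl)ethynyl]zinc | CC[Zn]C#Cc1ccc(OC)cc1 | intermediate
4 | (R)-1-(3,4-dimethoxyphenyl)-3-(4-methoxyphenyl)prop-2-yn-1-ol | COc1ccc(cc1)C#C[C@H](O)c1ccc(OC)c(OC)c1 | intermediate
5 | (R)-{[1-(3,4-dimethoxyphenyl)-3-(4-methoxyphenyl)prop-2-yn-1-yl]oxy}tri(propan-2-yl)silane | COc1ccc(cc1)C#C[C@H](O[Si](C(C)C)(C(C)C)C(C)C)c1ccc(OC)c(OC)c1 | intermediate
6 | (S,Z)-{[1-(3,4-dimethoxyphenyl)-3-(4-methoxyphenyl)prop-2-en-1-yl]oxy}tri(propan-2-yl)silane | COc1ccc(cc1)/C=C\[C@H](O[Si](C(C)C)(C(C)C)C(C)C)c1ccc(OC)c(OC)c1 | intermediate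
7 | trichloroacetyl chloride | ClC(Cl)(Cl)C(Cl)=O | starting material
8 | dichloroketene | ClC(Cl)=C=O | intermediate
9 | (3R,4S)-2,2-dichloro-4-[(S)-(3,4-dimethoxyphenyl){[tri(propan-2-yl)silyl]oxy}methyl]-3-(4-methoxyphenyl)cyclobutan-1-one (aryl and side chain cis) | COc1ccc(cc1)[C@H]2[C@@H]([C@H](O[Si](C(C)C)(C(C)C)C(C)C)c3ccc(OC)c(OC)c3)C(=O)C2(Cl)Cl | intermediate
10 | (2S,3R)-2-[(S)-(3,4-dimethoxyphenyl){[tri(propan-2-yl)silyl]oxy}methyl]-3-(4-methoxyphenyl)cyclobutan-1-one | COc1ccc(cc1)[C@H]2[C@@H]([C@H](O[Si](C(C)C)(C(C)C)C(C)C)c3ccc(OC)c(OC)c3)C(=O)C2 | intermediate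
11 | (4S,5S)-5-[(R)-(3,4-dimethoxyphenyl){[tri(propan-2-yl)silyl]oxy}methyl]-4-(4-methoxyphenyl)oxolan-2-one | COc1ccc(cc1)[C@H]2[C@@H]([C@H](O[Si](C(C)C)(C(C)C)C(C)C)c3ccc(OC)c(OC)c3)OC(=O)C2 | intermediate
12 | sodium (4S,5S)-5-[(R)-(3,4-dimethoxyphenyl){[tri(propan-2-yl)silyl]oxy}methyl]-4-(4-methoxyphenyl)-4,5-dihydrofuran-2-olate (sodium enolate of 11) | COc1ccc(cc1)[C@H]2[C@@H]([C@H](O[Si](C(C)C)(C(C)C)C(C)C)c3ccc(OC)c(OC)c3)OC(O[Na])=C2 | intermediate
13 | (3R,4R,5S)-5-[(R)-(3,4-dimethoxyphenyl){[tri(propan-2-yl)silyl]oxy}methyl]-3-hydroxy-4-(4-methoxyphenyl)oxolan-2-one (hydroxyl trans to anisyl) | COc1ccc(cc1)[C@H]2[C@@H]([C@H](O[Si](C(C)C)(C(C)C)C(C)C)c3ccc(OC)c(OC)c3)OC(=O)[C@@H]2O | intermediate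
14 | (3S,4S,5S)-5-[(R)-(3,4-dimethoxyphenyl){[tri(propan-2-yl)silyl]oxy}methyl]-4-(4-methoxyphenyl)-2-oxooxolan-3-yl benzoate (all-cis) | COc1ccc(cc1)[C@H]2[C@@H]([C@H](O[Si](C(C)C)(C(C)C)C(C)C)c3ccc(OC)c(OC)c3)OC(=O)[C@H]2OC(=O)c4ccccc4 | intermediate
15 | (2S,3R,4S,5R)-5-(3,4-dimethoxyphenyl)-3-(4-methoxyphenyl)-5-{[tri(propan-2-yl)silyl]oxy}pentane-1,2,4-triol | COc1ccc(cc1)[C@@H]([C@@H]([C@H](O[Si](C(C)C)(C(C)C)C(C)C)c2ccc(OC)c(OC)c2)O)[C@H](O)CO | intermediate
16 | (2S,3R,4S,5R)-5-(3,4-dimethoxyphenyl)-2,4-dihydroxy-3-(4-methoxyphenyl)-5-{[tri(propan-2-yl)silyl]oxy}pentyl 4-methylbenzenesulfonate | COc1ccc(cc1)[C@@H]([C@@H]([C@H](O[Si](C(C)C)(C(C)C)C(C)C)c2ccc(OC)c(OC)c2)O)[C@H](O)COS(=O)(=O)c3ccc(C)cc3 | intermediate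
17 | (3S,4R,5S)-5-[(R)-(3,4-dimethoxyphenyl){[tri(propan-2-yl)silyl]oxy}methyl]-4-(4-methoxyphenyl)oxolan-3-ol | COc1ccc([C@H]2[C@@H]([C@H](O[Si](C(C)C)(C(C)C)C(C)C)c3ccc(OC)c(OC)c3)OC[C@H]2O)cc1 | intermediate
18 | (3S,4R,5S)-5-[(R)-(3,4-dimethoxyphenyl)(hydroxy)methyl]-4-(4-methoxyphenyl)oxolan-3-ol | COc1ccc([C@H]2[C@@H]([C@H](O)c3ccc(OC)c(OC)c3)OC[C@H]2O)cc1 | target

Total step count: 11
Longest linear sequence: 11 steps (from 1 and 2 to 18)

Steps most likely to fail

1. Step 4 (cycloaddition). Facial discrimination by C6 alone may be insufficient, because in the hydrogen-eclipsed conformer the silyloxy group and the dimethoxyphenyl ring each flank one alkene face. Zinc chloride may also ionise the benzylic, allylic C6–O bond. The fallback sets out from 6 and replaces the ketene by a chiral keteniminium ion, which adds reagent control and avoids zinc salts and chlorine. 1-(trans-2,5-Dimethylpyrrolidin-1-yl)ethan-1-one (one enantiomer) is activated with Tf2O and 2,6-di-tert-butylpyridine in 1,2-dichloroethane to give the keteniminium triflate F1. This adds to 6 with the same regiochemistry (iminium carbon to C2, methylene to C3) to give the cyclobutaniminium triflate F2. Aqueous NaHCO3 hydrolysis then releases cyclobutanone 10, where the route is rejoined with step 5 no longer needed. The auxiliary is taken in whichever hand proves to be the matched partner of the C6 centre.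

2. Step 8 (inversion at C4). Benzoate must attack on the face syn to the C3 anisyl group; if this is slow, the oxyphosphonium ion may be diverted to acyl transfer with retention or to decomposition. The fallback sets out from 13 and separates activation from displacement. Tf2O and pyridine in CH2Cl2 at −20 °C give the α-trifluoromethanesulfonate F3. This is displaced with CsOBz and 18-crown-6 in toluene at rt, an SN2 reaction with a far better, non-nucleophilic leaving group, and the route is rejoined at 14.

3. Step 10 (ring closure of the triol). Chemoselectivity among three hydroxyl groups may be lost, through sulfonylation of a secondary hydroxyl or closure of the C4 oxygen onto C5 to give an epoxide. The fallback sets out from 14 and never opens the ring. i-Bu2AlH (excess, CH2Cl2, −78 °C) reduces the lactone to the lactol F4 and removes the benzoate. Et3SiH with BF3·OEt2 (CH2Cl2, −78 → −40 °C) then reduces the lactol through its oxocarbenium ion to the cyclic ether, and the route is rejoined at 17. The temperature is kept low so that the benzylic C6–O bond does not ionise.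

Further compounds
F1 | step 4 | keteniminium triflate from 1-(trans-2,5-dimethylpyrrolidin-1-yl)ethan-1-one (1-ethenylidene-trans-2,5-dimethylpyrrolidin-1-ium trifluoromethanesulfonate; the structures of F1 and F2 do not show the hand of the auxiliary) | C=C=[N+]1C(C)CCC1C.[O-]S(=O)(=O)C(F)(F)F
F2 | step 4 | cyclobutaniminium triflate corresponding to 10, with the trans-2,5-dimethylpyrrolidinium nitrogen doubly bonded to C5 in place of the carbonyl oxygen | COc1ccc(cc1)[C@H]2[C@@H]([C@H](O[Si](C(C)C)(C(C)C)C(C)C)c3ccc(OC)c(OC)c3)C(=[N+]4C(C)CCC4C)C2.[O-]S(=O)(=O)C(F)(F)F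
F3 | step 8 | (3R,4S,5S)-5-[(R)-(3,4-dimethoxyphenyl){[tri(propan-2-yl)silyl]oxy}methyl]-4-(4-methoxyphenyl)-2-oxooxolan-3-yl trifluoromethanesulfonate (sulfonate trans to anisyl) | COc1ccc(cc1)[C@H]2[C@@H]([C@H](O[Si](C(C)C)(C(C)C)C(C)C)c3ccc(OC)c(OC)c3)OC(=O)[C@@H]2OS(=O)(=O)C(F)(F)F
F4 | step 10 | (3S,4R,5S)-5-[(R)-(3,4-dimethoxyphenyl){[tri(propan-2-yl)silyl]oxy}methyl]-4-(4-methoxyphenyl)oxolane-2,3-diol (lactol, mixture of C2 anomers) | COc1ccc([C@H]2[C@@H]([C@H](O[Si](C(C)C)(C(C)C)C(C)C)c3ccc(OC)c(OC)c3)OC(O)[C@H]2O)cc1
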